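The temperatures and times of the flasks differed, but the clue I used lay in the charges. I had two earlier runs in which starting material and reagent, with a catalyst, give product, and I had to say what north and south hold at their stops.

common to all: reagent 0.275 M; free catalyst 0.32 mM
- oak: starting material 0.36 M; temperature 105 °C; run made earlier
- larch: starting material 0.63 M; temperature 116 °C; run made earlier
- north: starting material 0.25 M; temperature 110 °C; time 8.0 min
- south: starting material 0.40 M; temperature 110 °C; time 12 min

| run | time / min | product / % | starting material / % |
|---|---|---|---|
| oak | 1.00 | 12.5 | 87.5 |
| oak | 3.00 | 35.8 | 64.8 |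
| oak | 5.00 | 54.9 | 44.4 |
| oak | 8.00 | 74.8 | 26.9 |
| larch | 1.00 | 14.0 | 85.9 |
| larch | 3.00 | 38.4 | 61.2 |
| larch | 5.00 | 43.3 | 56.4 |
| larch | 8.00 | 42.8 | 56.1 |

(readings scatter by 0.5 percentage points)

- which of the two ends with the higher amount of product, in percent of the starting material charged ("neither" if they lie within 2 percentage points) (north / south / neither)
- product at the end, in percent of the starting material charged, north
- product at the end, in percent of the starting material charged, south



In the larch run the product stood at 43.3% at 5.00 min and 42.8% at 8.00 min, with starting material still present at 56.1%. I wrote a balance for the reagent, assuming one reagent spent per product: reagent left equals reagent charged minus product formed. Larch had formed 0.273 M against 0.275 M charged, so two amounts mattered, the reagent charge and the starting-material charge. Their ratio, in larch 43.7%, I called the ceiling Y, the percent of product that the reagent charge pays for when reagent is the limiting reagent.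

South has the same reagent charge as larch, so its Y is the larch value scaled by the ratio of the starting-material charges, 68.8%, since it has less reagent than starting material. For north, the reagent exceeds the starting material, the same scaling gives Y = 110%, and the charge of starting material is the cap. Oak had turned 0.269 M by 8.00 min at 105 °C, so I expected south, hotter and running 12 min, to reach its Y, and north to end higher, though I set no figure of my own on it.

The forecast said north, with 83% for north and 68.3% for south, holding that “The rate hardly depends on reagent until it is nearly gone”.

The flasks gave north, with 93.3% for north and 68.7% for south.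

    starting material + catalyst intermediate B ⇌ catalyst intermediate C (K = 2.10 M⁻¹, k = 85.0 M⁻¹ s⁻¹, Ea = 37.0 kJ mol⁻¹, ΔH = −17.0 kJ mol⁻¹)
    reagent + free catalyst → catalyst intermediate A (k = 620 M⁻¹ s⁻¹, Ea = 60.0 kJ mol⁻¹)
    catalyst intermediate C ⇌ free catalyst + product (K = 4.60 M, k = 100 s⁻¹, Ea = 71.0 kJ mol⁻¹, ΔH = 30.0 kJ mol⁻¹)
    catalyst intermediate A ⇌ released group + catalyst intermediate B (K = 0.160 M, k = 4.20 s⁻¹, Ea = 78.0 kJ mol⁻¹, ΔH = −26.0 kJ mol⁻¹)
    (constants at 110 °C)

South's slowest mode at 12.0 min had a half-life of 0.0977 min, far shorter than its 12 min, and it stood at its Y of 68.8% with 0% reagent left. North at 8.0 min still held 6.7% of its starting material and 15% of its reagent, and reached 100% by 80.0 min.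

A neighbour of south charged with 1.6 M of starting material has, from the larch value scaled in the same way, Y = 17.2%, and computed it ends at 17.2%, with 0% reagent left.

The data were generated by integration for an exercise; scatter was added.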